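## The problem

Compound 17 is epicatechin-(4β→6)-catechin-(4α→6)-catechin: three flavan-3-ol units joined by two diarylmethine bonds, each running from C4 of one unit to C6 of ring A of the next. It holds eight stereocentres: C2 and C3 of the lower unit, and C2, C3 and C4 of the middle and upper units. The lower and middle units are 2,3-trans (catechin), the upper unit is 2,3-cis (epicatechin), and both interflavan bonds are 3,4-trans. Within one unit the C3 oxygen can steer a new bond at C4 to the opposite face, but the units are too far apart to relay configuration across an interflavan bond, so each unit needs its own stereochemical source. Both linkages go to C6, although C8 is the more nucleophilic carbon of a 5,7-dioxygenated ring A, so regiochemistry has to be imposed. The twelve phenols are sensitive to air and base, and the interflavan bonds are benzylic bonds to phloroglucinol-type rings that cleave under acid, so the last steps must be neutral. The feature that opens the route is ring C of the upper unit: its C4 is bonded to C6 of the middle unit, to C3 (trans to the C3 hydroxyl) and to C4a of a ring A that is simply a symmetric 3,5-dioxygenated phenyl ether of the C2 oxygen. The chain O1–C2–C3–C4 can therefore be an aryl ether tether ending in a trans C3–C4 epoxide whose benzylic carbon is C4.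

## Retrosynthesis

Units are called upper, middle and lower; atoms carry flavan numbering within each unit.

**17 from 16.** All fourteen O–benzyl bonds and the two C8–Br bonds are cut. Benzyl on every protected oxygen and bromine as the only blocking group allow one neutral hydrogenolysis to finish the synthesis. Compound 16 differs from 17 only in these groups. The forward step must leave the cyclic benzylic C2–O1 ethers and the interflavan bonds intact.

**16 from 15.** The bond C4–C4a of the upper unit is cut, which opens ring C of that unit to the epoxy aryl ether 15. The neighbouring cut, C4(upper)–C6(middle), is the usual intermolecular flavan coupling; it would need a second flavanol from the chiral pool and would leave the C4 configuration to substrate bias. The chosen cut turns the diarylmethine stereocentre into an epoxide carbon of defined configuration and uses a nucleophile ring with two equivalent ortho carbons. The forward reaction must open the epoxide at C4 only, with inversion, and close a six-membered ring.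

**15 from 13 and 14.** The C2–O aryl ether bond is cut to the epoxy alcohol 13 and commercial 3,5-bis(benzyloxy)phenol 14. This bond is chosen because a Mitsunobu reaction forms it with inversion. That inversion converts the erythro epoxy alcohol, the natural outcome of a Sharpless epoxidation, into the threo relation that becomes 2,3-cis. The carbinol must not ionise.

**13 from 12 from 11.** The epoxide oxygen and the carbinol hydrogen are removed, leading to the (E)-enone 11. The E double bond fixes the trans-epoxide, a CBS reduction sets the carbinol, and the tartrate-controlled epoxidation sets C3 and C4 while rejecting any wrong carbinol epimer. Enone 11 has no stereocentre in the upper portion.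

**11 from 8 and 9.** The Cα=Cβ bond is cut to aldehyde 8 and commercial 3',4'-bis(benzyloxy)acetophenone 9. Ketone 9 brings ring B, C2 and C3 of the upper unit; the aldehyde carbon becomes C4. A Claisen–Schmidt condensation is asked to give the E isomer only.

**8 from 6.** The formyl group on middle C6 is removed. In dimer 6 this is the only unsubstituted ring A carbon, because both C8 positions carry bromine and lower C6 carries the middle unit, so electrophilic formylation has one site.

**6 from 5 and 4.** The bond middle C4–lower C6 is cut. Both halves come from the same monomer 4: once as the nucleophile, and once, after C4 oxidation to 5, as the electrophile. Bromine at C8 directs the nucleophile to C6. The coupling must go 3,4-trans.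

**5, 4, 3 and 2 from 1.** C4 alkoxylation, C8 bromination and benzylation lead back to (+)-catechin 1. Catechin supplies four of the eight stereocentres directly and controls a fifth (middle C4).

## Roads not taken

Alternative 1: The cut runs through ring C of the lower unit, at O1–C8a and C4–C4a. In the forward step CsF would unmask an aryne across C4a–C8a of the future lower ring A from the silyl triflate A2, which already carries the upper and middle units. The sodium alkoxide of the tosyloxy alcohol A3 (made with NaH) would add at C8a, and the aryl anion left at C4a would displace the tosylate, giving the fully benzylated trimer A1.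
- Merits: two bonds and a ring form in one flask under basic conditions that respect both interflavan bonds, and the C5 alkoxy group should direct the alkoxide to C8a as required.
- Weak points: the ring being built is that of plain catechin, the one unit that can be bought with its stereocentres in place. The two C4→C6 bonds and their 3,4-trans configurations still have to be solved beforehand. A2 needs an ortho-silyl triflate on a hexasubstituted ring already attached to a dimer. The alkoxide of A3 can close to an oxetane or eliminate before it meets the aryne, and the hindered aryl anion may be protonated before it alkylates.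
- Comparison: this road is better in that no acid-labile epoxide is handled and no bromine is needed. The chosen plan sets against this the direct use of catechin for two units and a key step that fixes a stereocentre of the difficult linkage.

Alternative 2: Three bonds of ring A of the middle unit are cut (C4a–C8a, C5–C6, C8–C8a). Heating the siloxycyclobutenone A5, which carries the upper unit, with the siloxyalkyne A6, which carries the middle C4–C2 chain and the lower unit, would give the phenol A4. The sequence is electrocyclic opening to a vinylketene, [2+2] addition, a second opening and 6π closure. The free C8a hydroxyl of A4 would then have to displace the activated C2 oxygen with inversion to close the pyran.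
- Merits: the substitution pattern of the central ring is written into the partners, so both C6 linkages are fixed by construction without bromine. Convergence is the highest of all the plans, and the step is thermal and neutral.
- Weak points: A5 already contains the upper diarylmethine stereocentre and A6 a propargylic stereocentre bearing the lower unit, so the hardest stereocentres are only moved into two long fragment syntheses. Two very bulky partners must meet at a fully substituted ring at elevated temperature, where ketene dimerisation and alkyne decomposition compete. A ring closure at a benzylic carbon and silyl removals still follow.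
- Comparison: this road is superior in regiochemical certainty and convergence. The chosen plan answers with far fewer steps, with stereocentres from the chiral pool, and with the upper C4 centre settled inside the key step.

Alternative 3: The bonds C3–C4 and O1–C2 of ring C of the middle unit are cut. A chiral phosphoric acid would dehydrate the ortho-hydroxy diarylcarbinol A8 to an ortho-quinone methide, which would add the enol acetate A9 in a [4+2] reaction to give the trimer A7 with a middle 3-O-acetate.
- Merits: two bonds, one ring and three contiguous stereocentres arise in one catalytic step, and the E geometry of A9 maps onto the 2,3-trans relation of the middle unit.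
- Weak points: the acetoxy-bearing carbon of A9 must bond to the methide carbon, so the aryl group has to dominate the polarisation against the enol oxygen. Endo/exo selectivity decides the 3,4 relation. The catalyst must impose a face on a methide carbon that carries a whole di-ortho-substituted flavan unit. A8 already contains the upper–middle bond and needs exactly one free phenol. The acid that forms the quinone methide threatens that interflavan bond, and the acetate costs a further step.
- Comparison: this road creates more stereochemistry per step (three centres against one) and would be shorter if A8 were at hand. The chosen plan sets against this that the three stereocentres of the middle unit come free with catechin, and that its one new centre follows from an epoxide of fixed configuration.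

Key step: step 11

Remark: compound 5 is taken on as the mixture of C4 epimers formed in the oxidation, because C4 is planarised when it ionises in step 5.

Step 1
Reactants: 1 (+)-catechin
Product: 2 5,7,3',4'-tetra-O-benzyl-(+)-catechin (2R,3S, free 3-OH)
Conditions: BnBr, K2CO3, DMF, 0 °C to rt
Reagents that add atoms: benzyl bromide, BrCc1ccccc1
Why: Williamson etherification; K2CO3 deprotonates only the four phenols, so the aliphatic 3-OH stays free and no stereocentre is touched.

Step 2
Reactants: 2 5,7,3',4'-tetra-O-benzyl-(+)-catechin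
Product: 3 3,5,7,3',4'-penta-O-benzyl-(+)-catechin
Conditions: NaH, BnBr, DMF, 0 °C to rt
Reagents that add atoms: benzyl bromide, BrCc1ccccc1
Why: Williamson etherification of the secondary alkoxide; with the phenols already capped there is no quinone methide pathway for C2 epimerisation.

Step 3
Reactants: 3 3,5,7,3',4'-penta-O-benzyl-(+)-catechin
Product: 4 8-bromo-3,5,7,3',4'-penta-O-benzyl-(+)-catechin
Conditions: NBS, CH2Cl2, −78 °C to rt
Reagents that add atoms: N-bromosuccinimide, O=C1CCC(=O)N1Br
Why: Electrophilic aromatic bromination; C8 is the most nucleophilic carbon of the 5,7-dialkoxy ring A, so one equivalent of NBS should brominate there and leave C6 as the only nucleophilic site.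

Step 4
Reactants: 4 8-bromo-3,5,7,3',4'-penta-O-benzyl-(+)-catechin
Product: 5 8-bromo-4-(2-ethoxyethoxy)-3,5,7,3',4'-penta-O-benzylcatechin (C4 epimers)
Conditions: DDQ, 2-ethoxyethanol, CH2Cl2, rt
Reagents that add atoms: 2-ethoxyethanol, CCOCCO
Why: DDQ benzylic oxidation; hydride abstraction at C4 gives a cation stabilised by O5 and O7 that the alcohol traps. The C4 configuration is irrelevant because it is erased in step 5.

Step 5
Reactants: 5 8-bromo-4-(2-ethoxyethoxy)-3,5,7,3',4'-penta-O-benzylcatechin, 4 8-bromo-3,5,7,3',4'-penta-O-benzyl-(+)-catechin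
Product: 6 8-bromo-penta-O-benzylcatechin-(4α→6)-8-bromo-penta-O-benzylcatechin (middle C6 unsubstituted)
Conditions: TMSOTf (cat.), 4 (3 equiv), CH2Cl2, −78 °C; Et3N quench
Reagents that add atoms: none
Why: Lewis acid-mediated Friedel–Crafts flavan coupling through the C4 cation of 5; the C8 bromine leaves C6 of 4 as the only nucleophilic carbon. The nucleophile approaches C4 anti to the 3-benzyloxy group, which sets the 3,4-trans (4α) centre, and the excess of 4 suppresses further reaction at C6 of 5 or 6.

Step 6
Reactants: 6 8-bromo-penta-O-benzylcatechin-(4α→6)-8-bromo-penta-O-benzylcatechin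
Product: 8 middle-C6 carbaldehyde of dimer 6, via iminium chloride 7 (not isolated)
Conditions: POCl3, DMF, ClCH2CH2Cl, 60 °C; then aq NaOAc
Reagents that add atoms: N,N-dimethylformamide, CN(C)C=O (formyl carbon); water, O (carbonyl oxygen on hydrolysis)
Why: Vilsmeier–Haack formylation; middle C6, flanked by two benzyloxy groups, is the only free ring A carbon in 6, and the catechol-type B rings are much less nucleophilic. Iminium salt 7 is hydrolysed in the buffered work-up.

Step 7
Reactants: 8 middle-C6 carbaldehyde of dimer 6, 9 3',4'-bis(benzyloxy)acetophenone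
Product: 11 (E)-enone joining middle C6 to the 3,4-bis(benzyloxy)benzoyl group, via aldol adduct 10 (not isolated)
Conditions: KOH, THF/EtOH, rt to 40 °C
Reagents that add atoms: none
Why: Claisen–Schmidt condensation of a non-enolisable aldehyde with a methyl ketone; adduct 10 dehydrates by E1cB to the conjugated enone, and the E isomer is the thermodynamic product.

Step 8
Reactants: 11 (E)-enone
Product: 12 (1R,2E)-1-[3,4-bis(benzyloxy)phenyl]-3-(middle C6 of dimer)prop-2-en-1-ol
Conditions: (S)-Me-CBS (cat.), catecholborane, toluene, −78 °C; MeOH, then aq NaOH wash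
Reagents that add atoms: none
Why: Corey–Bakshi–Shibata 1,2-reduction; with the aryl group as the larger carbonyl substituent the (S)-oxazaborolidine should deliver hydride to the face that gives the (R)-carbinol. Catecholborane at low temperature avoids hydroboration of the alkene, and any (S)-epimer is rejected in step 9.

Step 9
Reactants: 12 (1R,2E)-allylic alcohol
Product: 13 (1S,2S,3S)-1-[3,4-bis(benzyloxy)phenyl]-2,3-epoxy-3-(middle C6 of dimer)propan-1-ol (erythro, trans-epoxide)
Conditions: Ti(OiPr)4 (cat.), L-(+)-DIPT, t-BuOOH, 4 Å MS, CH2Cl2, −20 °C; aq NaOH/brine work-up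
Reagents that add atoms: tert-butyl hydroperoxide, CC(C)(C)OO
Why: Sharpless asymmetric epoxidation of a secondary (E)-allylic alcohol in its matched sense; L-(+)-tartrate delivers oxygen to the alkene face that gives the erythro epoxy alcohol from the (R)-carbinol, while the (S)-epimer reacts far more slowly. The E alkene gives the trans-epoxide, so C3 and C4 of the future upper unit are set here.

Step 10
Reactants: 13 erythro epoxy alcohol, 14 3,5-bis(benzyloxy)phenol
Product: 15 threo epoxy 3,5-bis(benzyloxy)phenyl ether (ether carbon inverted, epoxide unchanged)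
Conditions: PPh3, DIAD, toluene, 0 °C to rt
Reagents that add atoms: none
Why: Mitsunobu etherification; SN2 displacement of the oxyphosphonium group by the phenoxide inverts the carbinol, turning the erythro alcohol into the threo ether that maps onto 2,3-cis. The adjacent epoxide oxygen disfavours ionisation of the benzylic carbon.

Step 11
Reactants: 15 threo epoxy 3,5-bis(benzyloxy)phenyl ether
Product: 16 tetradeca-O-benzyl-8-bromo(middle)-8-bromo(lower)-epicatechin-(4β→6)-catechin-(4α→6)-catechin with free upper 3-OH
Conditions: BF3·OEt2 (0.3 equiv), CH2Cl2, −78 °C; Et3N quench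
Reagents that add atoms: none
Why: Coordination of BF3 to the epoxide oxygen weakens the C4–O bond, the one benzylic to the electron-rich ring A of the middle unit; an ortho carbon of the phenyl ether attacks C4 on the face opposite the leaving oxygen, and the arenium ion passes its proton to the alkoxide, which frees the C3 hydroxyl and the Lewis acid. The closest known reaction type is the Lewis acid-mediated intramolecular Friedel–Crafts epoxy–arene cyclisation of aryl 3-arylglycidyl ethers to trans-4-arylchroman-3-ols. The new ring, ring C of the upper unit, is six-membered and forms by the endo mode of epoxide opening (6-endo); the 5-exo closure at C3 would give a dihydrobenzofuran, but C3 has no benzylic activation. The one new stereocentre, upper C4, is controlled by the epoxide configuration through inversion and comes out 3,4-trans (4β); C2 and C3 are not touched, so the 2,3-cis relation from steps 9 and 10 is carried through. The step needs anti opening to outrun a free benzylic cation, which would scramble C4 or undergo a 1,2-hydride shift to a ketone (Meinwald rearrangement); low temperature, a substoichiometric Lewis acid, the tethered and highly nucleophilic trioxygenated ring and the inductive pull of the middle C8 bromine all work in that direction. The nucleophile offers no regiochemical choice because its two ortho carbons are equivalent, and no other ring A can compete because middle C8 and lower C8 carry bromine and lower C6 is substituted.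

Step 12
Reactants: 16 tetradeca-O-benzyl dibromo trimer
Product: 17 epicatechin-(4β→6)-catechin-(4α→6)-catechin (CNP0163146.4)
Conditions: H2 (1 atm), Pd(OH)2/C, Et3N, THF/MeOH/H2O, rt
Reagents that add atoms: none
Why: Heterogeneous hydrogenolysis over Pd(OH)2/C cleaves the fourteen benzyl ethers and hydrodebrominates both aryl bromides. Et3N takes up the HBr so the acid-labile interflavan bonds stay intact, and the cyclic benzylic C2–O1 ethers are expected to survive as they do in related flavan deprotections.

Compound list

1 | (+)-catechin, (2R,3S)-2-(3,4-dihydroxyphenyl)chromane-3,5,7-triol | Oc1cc(O)c2c(c1)O[C@H](c1ccc(O)c(O)c1)[C@@H](O)C2 | starting material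

2 | 5,7,3',4'-tetra-O-benzyl-(+)-catechin (2R,3S) | c1c(OCc9ccccc9)cc2c(c1OCc9ccccc9)C[C@H](O)[C@@H](c8ccc(OCc9ccccc9)c(OCc9ccccc9)c8)O2 | intermediate

3 | 3,5,7,3',4'-penta-O-benzyl-(+)-catechin (2R,3S) | c1c(OCc9ccccc9)cc2c(c1OCc9ccccc9)C[C@H](OCc9ccccc9)[C@@H](c8ccc(OCc9ccccc9)c(OCc9ccccc9)c8)O2 | intermediate

4 | 8-bromo-3,5,7,3',4'-penta-O-benzyl-(+)-catechin (2R,3S) | c1c(OCc9ccccc9)c(Br)c2c(c1OCc9ccccc9)C[C@H](OCc9ccccc9)[C@@H](c8ccc(OCc9ccccc9)c(OCc9ccccc9)c8)O2 | intermediate

5 | 8-bromo-4-(2-ethoxyethoxy)-3,5,7,3',4'-penta-O-benzylcatechin (2,3-trans; C4 epimers) | c1c(OCc9ccccc9)c(Br)c2c(c1OCc9ccccc9)C(OCCOCC)[C@H](OCc9ccccc9)[C@@H](c8ccc(OCc9ccccc9)c(OCc9ccccc9)c8)O2 | intermediate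

6 | 8-bromo-penta-O-benzylcatechin-(4α→6)-8-bromo-penta-O-benzylcatechin (both units 2,3-trans; middle C4 aryl trans to 3-OBn; middle C6–H) | c1c(OCc9ccccc9)c(Br)c2c(c1OCc9ccccc9)[C@@H](c5c(OCc9ccccc9)c(Br)c6c(c5OCc9ccccc9)C[C@H](OCc9ccccc9)[C@@H](c8ccc(OCc9ccccc9)c(OCc9ccccc9)c8)O6)[C@H](OCc9ccccc9)[C@@H](c8ccc(OCc9ccccc9)c(OCc9ccccc9)c8)O2 | intermediate

7 | N,N-dimethyliminium chloride on middle C6 of dimer 6 | C[N+](C)=Cc1c(OCc9ccccc9)c(Br)c2c(c1OCc9ccccc9)[C@@H](c5c(OCc9ccccc9)c(Br)c6c(c5OCc9ccccc9)C[C@H](OCc9ccccc9)[C@@H](c8ccc(OCc9ccccc9)c(OCc9ccccc9)c8)O6)[C@H](OCc9ccccc9)[C@@H](c8ccc(OCc9ccccc9)c(OCc9ccccc9)c8)O2.[Cl-] | intermediate (not isolated)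

8 | dimer 6 with a formyl group on middle C6 | O=Cc1c(OCc9ccccc9)c(Br)c2c(c1OCc9ccccc9)[C@@H](c5c(OCc9ccccc9)c(Br)c6c(c5OCc9ccccc9)C[C@H](OCc9ccccc9)[C@@H](c8ccc(OCc9ccccc9)c(OCc9ccccc9)c8)O6)[C@H](OCc9ccccc9)[C@@H](c8ccc(OCc9ccccc9)c(OCc9ccccc9)c8)O2 | intermediate

9 | 3',4'-bis(benzyloxy)acetophenone | CC(=O)c1ccc(OCc2ccccc2)c(OCc2ccccc2)c1 | starting material

10 | aldol adduct, 1-[3,4-bis(benzyloxy)phenyl]-3-hydroxy-3-(middle C6 of dimer)propan-1-one (carbinol epimers) | O=C(c8ccc(OCc9ccccc9)c(OCc9ccccc9)c8)CC(O)c1c(OCc9ccccc9)c(Br)c2c(c1OCc9ccccc9)[C@@H](c5c(OCc9ccccc9)c(Br)c6c(c5OCc9ccccc9)C[C@H](OCc9ccccc9)[C@@H](c8ccc(OCc9ccccc9)c(OCc9ccccc9)c8)O6)[C@H](OCc9ccccc9)[C@@H](c8ccc(OCc9ccccc9)c(OCc9ccccc9)c8)O2 | intermediate (not isolated)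

11 | (E)-1-[3,4-bis(benzyloxy)phenyl]-3-(middle C6 of dimer)prop-2-en-1-one | O=C(c8ccc(OCc9ccccc9)c(OCc9ccccc9)c8)/C=C/c1c(OCc9ccccc9)c(Br)c2c(c1OCc9ccccc9)[C@@H](c5c(OCc9ccccc9)c(Br)c6c(c5OCc9ccccc9)C[C@H](OCc9ccccc9)[C@@H](c8ccc(OCc9ccccc9)c(OCc9ccccc9)c8)O6)[C@H](OCc9ccccc9)[C@@H](c8ccc(OCc9ccccc9)c(OCc9ccccc9)c8)O2 | intermediate

12 | (1R,2E)-1-[3,4-bis(benzyloxy)phenyl]-3-(middle C6 of dimer)prop-2-en-1-ol | O[C@@H](c8ccc(OCc9ccccc9)c(OCc9ccccc9)c8)/C=C/c1c(OCc9ccccc9)c(Br)c2c(c1OCc9ccccc9)[C@@H](c5c(OCc9ccccc9)c(Br)c6c(c5OCc9ccccc9)C[C@H](OCc9ccccc9)[C@@H](c8ccc(OCc9ccccc9)c(OCc9ccccc9)c8)O6)[C@H](OCc9ccccc9)[C@@H](c8ccc(OCc9ccccc9)c(OCc9ccccc9)c8)O2 | intermediate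

13 | (1S,2S,3S)-1-[3,4-bis(benzyloxy)phenyl]-2,3-epoxy-3-(middle C6 of dimer)propan-1-ol (erythro, trans-epoxide) | O[C@@H](c8ccc(OCc9ccccc9)c(OCc9ccccc9)c8)[C@@H]7O[C@H]7c1c(OCc9ccccc9)c(Br)c2c(c1OCc9ccccc9)[C@@H](c5c(OCc9ccccc9)c(Br)c6c(c5OCc9ccccc9)C[C@H](OCc9ccccc9)[C@@H](c8ccc(OCc9ccccc9)c(OCc9ccccc9)c8)O6)[C@H](OCc9ccccc9)[C@@H](c8ccc(OCc9ccccc9)c(OCc9ccccc9)c8)O2 | intermediate

14 | 3,5-bis(benzyloxy)phenol | Oc1cc(OCc2ccccc2)cc(OCc2ccccc2)c1 | starting material

15 | threo epoxy 3,5-bis(benzyloxy)phenyl ether (ether carbon inverted relative to 13; trans-epoxide as in 13; middle and lower units as in 6) | c1c(OCc9ccccc9)cc(OCc9ccccc9)cc1O[C@H](c8ccc(OCc9ccccc9)c(OCc9ccccc9)c8)[C@@H]7O[C@H]7c3c(OCc9ccccc9)c(Br)c4c(c3OCc9ccccc9)[C@@H](c5c(OCc9ccccc9)c(Br)c6c(c5OCc9ccccc9)C[C@H](OCc9ccccc9)[C@@H](c8ccc(OCc9ccccc9)c(OCc9ccccc9)c8)O6)[C@H](OCc9ccccc9)[C@@H](c8ccc(OCc9ccccc9)c(OCc9ccccc9)c8)O4 | intermediate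

16 | tetradeca-O-benzyl-8-bromo(middle)-8-bromo(lower)-epicatechin-(4β→6)-catechin-(4α→6)-catechin, free upper 3-OH (upper unit 2,3-cis-3,4-trans) | c1(OCc9ccccc9)cc(OCc9ccccc9)c2c(c1)O[C@H](c8ccc(OCc9ccccc9)c(OCc9ccccc9)c8)[C@H](O)[C@H]2c3c(OCc9ccccc9)c(Br)c4c(c3OCc9ccccc9)[C@@H](c5c(OCc9ccccc9)c(Br)c6c(c5OCc9ccccc9)C[C@H](OCc9ccccc9)[C@@H](c8ccc(OCc9ccccc9)c(OCc9ccccc9)c8)O6)[C@H](OCc9ccccc9)[C@@H](c8ccc(OCc9ccccc9)c(OCc9ccccc9)c8)O4 | intermediate

17 | epicatechin-(4β→6)-catechin-(4α→6)-catechin (CNP0163146.4) | Oc1cc(O)c2c(c1)O[C@H](c1ccc(O)c(O)c1)[C@H](O)[C@H]2c1c(O)cc2c(c1O)[C@@H](c1c(O)cc3c(c1O)C[C@H](O)[C@@H](c1ccc(O)c(O)c1)O3)[C@H](O)[C@@H](c1ccc(O)c(O)c1)O2 | target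

Total step count: 12. Longest linear sequence: 12 steps, from 1 to 17. Compounds 9 and 14 are bought and enter at steps 7 and 10, and compound 4 is used twice.

Steps least certain to work

For step 11, the key step, the danger is full ionisation at C4. The two ortho benzyloxy groups and the para ring oxygen of the middle ring A stabilise a free benzylic cation, and such a cation could close from either face, shift a hydride to give a ketone, or fragment. The fallback gives up the epoxide and makes the bond upper C4–middle C6 by the classical intermolecular route. Commercial (−)-epicatechin would be benzylated (BnBr, K2CO3) to 5,7,3',4'-tetra-O-benzyl-(−)-epicatechin F1. Oxidation with DDQ and 2-ethoxyethanol would give its 4-(2-ethoxyethoxy) derivative F2. F2 would then be coupled with dimer 6 under TMSOTf at −78 °C. Middle C6 is the only free ring A carbon of 6, and attack anti to the C3 oxygen of the 2,3-cis electrophile gives the 4β bond. This fallback sets out from 6 and returns to the route at 16.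

For step 9 the danger is opening of the newly formed, very electron-rich benzylic epoxide by the Lewis-acidic titanium alkoxide, through solvolysis by isopropanol or hydroperoxide or through rearrangement, before it can be isolated. The fallback is a dioxirane epoxidation of 12 without any Lewis acid. It would use the enantiomer of the D-fructose-derived Shi ketone, which should attack the same alkene face as L-(+)-tartrate, with KHSO5 (as 2KHSO5·KHSO4·K2SO4) and K2CO3 buffer near pH 10.5. It sets out from 12 and returns at 13, and it makes no new compound (F0).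

For step 10 the danger is partial ionisation of the oxyphosphonium intermediate at the electron-rich benzylic carbon, which would erode the C2 configuration, together with elimination. The fallback never substitutes at C2. Enone 11 would be reduced with the (R)-oxazaborolidine to the (S)-allylic alcohol F3. Shi epoxidation with the same ketone as above would give the threo epoxy alcohol F4. The aryl ether would then be made with retention by a Chan–Lam coupling of F4 with 3,5-bis(benzyloxy)phenylboronic acid, mediated by Cu(OAc)2 and pyridine under air, a method that tolerates the aryl bromides. This fallback sets out from 11 and returns at 15.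

For step 6 the danger is slow substitution at the hindered, bromine-deactivated C6, with acid-promoted fission of the interflavan bond under the forcing conditions that would then be needed. The fallback replaces electrophilic formylation by halogen–metal exchange. Dimer 6 would be iodinated at middle C6 with N-iodosuccinimide to the 6-iodo dimer F5. Selective iodine–magnesium exchange with iPrMgCl·LiCl at −40 °C, which leaves the two aryl bromides alone, and a DMF quench would give the aldehyde. This fallback sets out from 6 and returns at 8.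

Further compounds

F1 | step 11 | 5,7,3',4'-tetra-O-benzyl-(−)-epicatechin | c1c(OCc9ccccc9)cc2c(c1OCc9ccccc9)C[C@@H](O)[C@@H](c8ccc(OCc9ccccc9)c(OCc9ccccc9)c8)O2

F2 | step 11 | 4-(2-ethoxyethoxy)-5,7,3',4'-tetra-O-benzylepicatechin (C4 epimers) | c1c(OCc9ccccc9)cc2c(c1OCc9ccccc9)C(OCCOCC)[C@@H](O)[C@@H](c8ccc(OCc9ccccc9)c(OCc9ccccc9)c8)O2

F0 | step 9 | none | none

F3 | step 10 | (1S,2E)-1-[3,4-bis(benzyloxy)phenyl]-3-(middle C6 of dimer)prop-2-en-1-ol | O[C@H](c8ccc(OCc9ccccc9)c(OCc9ccccc9)c8)/C=C/c1c(OCc9ccccc9)c(Br)c2c(c1OCc9ccccc9)[C@@H](c5c(OCc9ccccc9)c(Br)c6c(c5OCc9ccccc9)C[C@H](OCc9ccccc9)[C@@H](c8ccc(OCc9ccccc9)c(OCc9ccccc9)c8)O6)[C@H](OCc9ccccc9)[C@@H](c8ccc(OCc9ccccc9)c(OCc9ccccc9)c8)O2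

F4 | step 10 | threo epoxy alcohol, carbinol epimer of 13 | O[C@H](c8ccc(OCc9ccccc9)c(OCc9ccccc9)c8)[C@@H]7O[C@H]7c1c(OCc9ccccc9)c(Br)c2c(c1OCc9ccccc9)[C@@H](c5c(OCc9ccccc9)c(Br)c6c(c5OCc9ccccc9)C[C@H](OCc9ccccc9)[C@@H](c8ccc(OCc9ccccc9)c(OCc9ccccc9)c8)O6)[C@H](OCc9ccccc9)[C@@H](c8ccc(OCc9ccccc9)c(OCc9ccccc9)c8)O2

F5 | step 6 | dimer 6 with iodine on middle C6 | Ic1c(OCc9ccccc9)c(Br)c2c(c1OCc9ccccc9)[C@@H](c5c(OCc9ccccc9)c(Br)c6c(c5OCc9ccccc9)C[C@H](OCc9ccccc9)[C@@H](c8ccc(OCc9ccccc9)c(OCc9ccccc9)c8)O6)[C@H](OCc9ccccc9)[C@@H](c8ccc(OCc9ccccc9)c(OCc9ccccc9)c8)O2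

A1 | alternative 1 | pentadeca-O-benzyl trimer | c1(OCc9ccccc9)cc(OCc9ccccc9)c2c(c1)O[C@H](c8ccc(OCc9ccccc9)c(OCc9ccccc9)c8)[C@H](OCc9ccccc9)[C@H]2c3c(OCc9ccccc9)cc4c(c3OCc9ccccc9)[C@@H](c5c(OCc9ccccc9)cc6c(c5OCc9ccccc9)C[C@H](OCc9ccccc9)[C@@H](c8ccc(OCc9ccccc9)c(OCc9ccccc9)c8)O6)[C@H](OCc9ccccc9)[C@@H](c8ccc(OCc9ccccc9)c(OCc9ccccc9)c8)O4

A2 | alternative 1 | upper–middle dimer carrying on middle C4 a 2,6-bis(benzyloxy)-3-(trimethylsilyl)-4-(trifluoromethylsulfonyloxy)phenyl group | c1(OCc9ccccc9)cc(OCc9ccccc9)c2c(c1)O[C@H](c8ccc(OCc9ccccc9)c(OCc9ccccc9)c8)[C@H](OCc9ccccc9)[C@H]2c3c(OCc9ccccc9)cc4c(c3OCc9ccccc9)[C@@H](c5c(OCc9ccccc9)cc(OS(=O)(=O)C(F)(F)F)c([Si](C)(C)C)c5OCc9ccccc9)[C@H](OCc9ccccc9)[C@@H](c8ccc(OCc9ccccc9)c(OCc9ccccc9)c8)O4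

A3 | alternative 1 | 1-[3,4-bis(benzyloxy)phenyl]-2-(benzyloxy)-3-(4-methylphenylsulfonyloxy)propan-1-ol with the catechin C2/C3 configuration | Cc1ccc(cc1)S(=O)(=O)OC[C@H](OCc1ccccc1)[C@@H](c1ccc(OCc2ccccc2)c(OCc2ccccc2)c1)O

A4 | alternative 2 | middle ring A as 5,7-bis(triisopropylsilyl ether) with free C8a phenol, pyran open | c1(OCc9ccccc9)cc(OCc9ccccc9)c2c(c1)O[C@H](c8ccc(OCc9ccccc9)c(OCc9ccccc9)c8)[C@H](OCc9ccccc9)[C@H]2c3c(O[Si](C(C)C)(C(C)C)C(C)C)cc(O)c(c3O[Si](C(C)C)(C(C)C)C(C)C)[C@@H](c5c(OCc9ccccc9)cc6c(c5OCc9ccccc9)C[C@H](OCc9ccccc9)[C@@H](c8ccc(OCc9ccccc9)c(OCc9ccccc9)c8)O6)[C@H](OCc9ccccc9)[C@@H](O[Si](CC)(CC)CC)c8ccc(OCc9ccccc9)c(OCc9ccccc9)c8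

A5 | alternative 2 | 3-(triisopropylsilyloxy)cyclobut-2-en-1-one bearing the perbenzylated upper unit (through its C4) on C2 | c1(OCc9ccccc9)cc(OCc9ccccc9)c2c(c1)O[C@H](c8ccc(OCc9ccccc9)c(OCc9ccccc9)c8)[C@H](OCc9ccccc9)[C@H]2C3=C(O[Si](C(C)C)(C(C)C)C(C)C)CC3=O

A6 | alternative 2 | triisopropylsiloxyalkyne bearing the middle C4–C2 chain and the lower unit | CC(C)[Si](C(C)C)(C(C)C)OC#C[C@@H](c5c(OCc9ccccc9)cc6c(c5OCc9ccccc9)C[C@H](OCc9ccccc9)[C@@H](c8ccc(OCc9ccccc9)c(OCc9ccccc9)c8)O6)[C@H](OCc9ccccc9)[C@@H](O[Si](CC)(CC)CC)c8ccc(OCc9ccccc9)c(OCc9ccccc9)c8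

A7 | alternative 3 | tetradeca-O-benzyl trimer, middle 3-O-acetate | c1(OCc9ccccc9)cc(OCc9ccccc9)c2c(c1)O[C@H](c8ccc(OCc9ccccc9)c(OCc9ccccc9)c8)[C@H](OCc9ccccc9)[C@H]2c3c(OCc9ccccc9)cc4c(c3OCc9ccccc9)[C@@H](c5c(OCc9ccccc9)cc6c(c5OCc9ccccc9)C[C@H](OCc9ccccc9)[C@@H](c8ccc(OCc9ccccc9)c(OCc9ccccc9)c8)O6)[C@H](OC(C)=O)[C@@H](c8ccc(OCc9ccccc9)c(OCc9ccccc9)c8)O4

A8 | alternative 3 | ortho-hydroxy diarylcarbinol joining the upper-unit-bearing ring A to lower C6 (carbinol epimers) | c1(OCc9ccccc9)cc(OCc9ccccc9)c2c(c1)O[C@H](c8ccc(OCc9ccccc9)c(OCc9ccccc9)c8)[C@H](OCc9ccccc9)[C@H]2c3c(OCc9ccccc9)cc(O)c(c3OCc9ccccc9)C(O)c5c(OCc9ccccc9)cc6c(c5OCc9ccccc9)C[C@H](OCc9ccccc9)[C@@H](c8ccc(OCc9ccccc9)c(OCc9ccccc9)c8)O6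

A9 | alternative 3 | (E)-2-[3,4-bis(benzyloxy)phenyl]vinyl acetate | CC(=O)O/C=C/c1ccc(OCc2ccccc2)c(OCc2ccccc2)c1
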